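The new flask's peak of intermediate cannot be copied from Wednesday's run, as your hunch has it, although both charge substrate and catalyst alike: the flask starts with a reagent concentration D of 20.0 mM, the drain concentration, which is lower than Wednesday's 30.0 mM.

| flask | substrate | reagent | catalyst | remark | time |
|---|---|---|---|---|---|
| Tuesday's | 14 mM | 2 equiv | 3.8 mol% | run made earlier |  |
| Monday's | 22 mM | 2 equiv | 3.8 mol% | run made earlier |  |
| Wednesday's | 10 mM | 3 equiv | 3.8 mol% | run made earlier |  |
| flask | 10 mM | 2.00 equiv | 3.8 mol% |  | 1.5 h |

- Tuesday's (time / min: intermediate / %, product / %): 1.00: 18.0, 24.3; 2.50: 13.1, 58.4; 6.00: 4.2, 89.6; 15.0: 0.2, 99.3; 40.0: 0.9, 98.9; 120: 1.4, 101.1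
- Monday's (time / min: intermediate / %, product / %): 1.00: 11.3, 47.0; 2.50: 4.9, 81.8; 6.00: 1.1, 99.6; 15.0: 0, 100.5; 40.0: 0, 99.6; 120: 0, 101.6
- Wednesday's (time / min: intermediate / %, product / %): 1.00: 18.4, 16.7; 3.00: 11.2, 54.3; 10.0: 1.8, 93.2; 30.0: 0.4, 100.2; 120: 0.5, 100.6

(each reading ± 1 percentage point)

- on the list of suspects stand: substrate + catalyst <-> catalyst + intermediate; reagent + catalyst + intermediate -> catalyst + product

* the moment within 1.5 h at which there is most intermediate, in min
* the amount of intermediate, in percent of the substrate charged, at that time

The catalyst is returned by each turnover, so its concentration can be frozen, and it stands once in the step that makes intermediate and once in the step that uses it, so it cancels from their ratio and acts on the time axis. With reagent frozen near its charge as well, the use of intermediate is pseudo-first-order with a rate constant proportional to D and to the catalyst, and, the catalyst cancelling, the height of the peak should fall as D rises. The runs are in line with this, as far as such sparse readings show: Tuesday's at 28.0 mM and Wednesday's at 30.0 mM, with catalyst at 0.532 mM and 0.380 mM, have highest readings of 18.0% and 18.4%, which lie 0.4 percentage points apart against a scatter of 1 point, while Monday's at 44.0 mM has its highest reading, 11.3%, at its first point, 1.00 min, where it may already be past its peak. With D below all of these, my reckoning expects for the new flask a peak above the 18.4% read in Wednesday's run, as an estimate and not a bound, and gives no finer figure. The forecast, by “hand integration”, goes further and names 21% (19% to 23%) at 1.5 min (1.1 min to 2 min).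

The flask peaks at 22.7% after 1.58 min, inside both of the forecast's ranges, and the peak is brief, with intermediate down to 5.69% after 0.150 h. At the peak, the flask's reagent still stands at 88.5% of its charge, which is 17.7 mM against the D of 20.0 mM frozen in the reckoning.

    substrate + catalyst ⇌ catalyst + intermediate (K = 1.60, k = 20.0 M⁻¹ s⁻¹)
    reagent + catalyst + intermediate → catalyst + product (k = 2000 M⁻² s⁻¹)

The neighbouring flask charges 6.5 mol% of catalyst, which is 0.650 mM against 0.380 mM, but its D remains 20.0 mM, so the reckoning expects the height unchanged, and that flask's peak of intermediate is 22.7%.

(The earlier runs and the new flask are calculated on assumed constants; noise was put on by code.)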